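In a one-step world a flask stops where a reactant ends or where the way back balances the way forward, and the level shows how far the charges went. The red flask, followed so far, is the flask asked about.

in all of them: starting material 0.50 M; free catalyst 0.6 mol%; second catalyst 0.057 mol%
- red: partner 1.3 equiv; impurity 0.35 mM; temperature 0 °C; the very flask that is asked about, followed so far
- ochre: partner 1.3 equiv; impurity 0.52 mM; temperature −15 °C; run made earlier
- flask: partner 1.30 equiv; impurity 0.35 mM; temperature 0 °C; time 8.0 d

| run | time / h | target / % |
|---|---|---|
| red | 15.0 | 21.6 |
| red | 30.0 | 27.4 |
| red | 50.0 | 29.9 |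
| red | 72.0 | 30.5 |
| red | 96.0 | 29.7 |
| red | 120 | 30.3 |
| ochre | 2.00 | 1.8 |
| ochre | 5.00 | 3.3 |
| ochre | 10.0 | 6.3 |
| ochre | 12.0 | 7.1 |
| ochre | 20.0 | 10.5 |
| ochre | 25.0 | 12.2 |
| ochre | 30.0 | 13.3 |

(scatter of a reading: 0.5 percentage points)

- ash: at 8.0 d raise the temperature by 20 K, then wait 8.0 d
- larch: at 8.0 d add partner, 50.0% of the amount charged, then wait 8.0 d
- oak: change nothing and wait 8.0 d more
- birch: at 8.0 d take out 90% of the target then present, then wait 8.0 d
- maple: at 8.0 d add free catalyst, 100% of the amount charged, then wait 8.0 d

1. target, in percent of the starting material first charged, at 8.0 d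
2. the remedy with the largest gain of target, or "none" below 2 percentage points (ash / larch / oak / birch / maple / none)
3. target present, with what was taken out counted in, in percent of the starting material first charged, after birch
4. target present, with what was taken out counted in, in percent of the starting material first charged, after maple

- target taken out counts as made
- "the catalyst" is free catalyst with its forms; second catalyst is a second catalyst
- additions bring no volume worth counting

The red curve opens steeply, with 21.6% of target at 15.0 h. Its readings from 50.0 h on average 30.1%, and the opening chord, carried on, crosses that level at 20.9 h, which marks the knee. Counting turnovers (the turnover number) gives 528 targets per second catalyst at the level, but 50.2 per free catalyst.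

Now suppose that one impurity removes one catalyst. The red flask holds 0.35 mM of impurity, less than its 3.00 mM of free catalyst but more than its 0.285 mM of second catalyst. The carried quantity is the titre, c(impurity) divided by c(second catalyst) as charged: 1.23. On this supposition a titre above one means that the impurity charged outlasts the second catalyst, and the red level is then the turnover number of second catalyst read above. The ochre run has a titre of 1.82 and, colder, reads 13.3% at 30.0 h, below red's 27.4% at 30.0 h. On the titre of the red flask, the reckoning made here stays near 30.1% at 8.0 d. No remedy changes the titre, added free catalyst included, so this reckoning names none.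

The forecast agrees on the level, with 30% (29.5% to 30.6%) now and 30% after birch. It parts on the remedy: it names maple, with 47% (41% to 52%), on the ground that “Fresh catalyst repeats the same integrated turnover”.

The flask gives 30.5% now, 30.5% after birch and 30.5% after maple, so the best remedy is none.

    starting material + free catalyst ⇌ free catalyst + open intermediate (K = 0.120, k = 0.0300 L mol⁻¹ s⁻¹, Ea = 49.0 kJ mol⁻¹, ΔH = −47.0 kJ mol⁻¹)
    second catalyst + open intermediate ⇌ catalyst intermediate (K = 860 L mol⁻¹, k = 4.60 L mol⁻¹ s⁻¹, Ea = 38.0 kJ mol⁻¹, ΔH = 33.0 kJ mol⁻¹)
    partner + catalyst intermediate → second catalyst + target (k = 0.0390 L mol⁻¹ s⁻¹, Ea = 63.0 kJ mol⁻¹)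
    second catalyst + impurity → spent catalyst (k = 1.50 L mol⁻¹ s⁻¹, Ea = 50.0 kJ mol⁻¹)
    open intermediate → side product (k = 1.10 × 10⁻⁵ s⁻¹, Ea = 90.0 kJ mol⁻¹)
    (constants at 0 °C)

In the flask, while impurity turned second catalyst into spent catalyst, target reached 24.1% by 19.2 h, when second catalyst stood at 1.53%, catalyst intermediate at 9.86% and spent catalyst at 88.6% of the second catalyst charged. From 96.0 h, with second catalyst at 0.0194%, target stayed near 30.5% while open intermediate fed side product, which reached 38.9% by 192 h. The titre of 1.23 leaves 18.7% of the impurity charged, and the flask holds 19% at 192 h. The neighbour flask with 0.23 mol% of second catalyst has a titre of 0.304, and it ended with spent catalyst at 30.4%, second catalyst at 69.6% and target at 98.5%.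

All runs stem from a simulated flask for an exercise; scatter was added.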